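(The constants belong to no real substance; the result is computed.)

The same charge of substrate and partner goes through a dosed flask, a closed flask and two flow tanks, and we compare the target each holds at its end.

all flasks: partner 0.360 M
- ash: substrate 0.20 M (fed, over 2.00 min); time 2.5 min; a stirred flask in which substrate is dosed at a steady rate over 2.00 min without added volume, worked up at 2.5 min
- maple: substrate 0.20 M; one stirred flow tank at steady state, fed with the mixture as stated, mean residence time 2.5 min
- larch: substrate 0.20 M; one stirred flow tank at steady state, fed with the mixture as stated, mean residence time 25.0 min
- elm: substrate 0.20 M; time 2.5 min; everything together in a closed stirred flask, run for 2.5 min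

    substrate ⇌ open intermediate (K1 = 0.80, k1 = 1.0 s⁻¹)
    partner → second intermediate (k2 = 0.049 s⁻¹)
    open intermediate + second intermediate ⇌ target (K3 = 2.2 L mol⁻¹, k3 = 0.74 L mol⁻¹ s⁻¹)
    2 open intermediate → homo product (k4 = 0.20 L mol⁻¹ s⁻¹)

- the set-up with the highest amount of target at the outlet or at the end, in percent of the substrate put in ("none" if the first two lie within 2 percentage points) (ash / maple / larch / elm / none)
- amount of target at the outlet or at the end, in percent of the substrate put in, ash
- amount of target at the outlet or at the end, in percent of the substrate put in, maple
- amount of target at the outlet or at the end, in percent of the substrate put in, larch
- amount of target at the outlet or at the end, in percent of the substrate put in, elm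

- percent here means substrate units held: one homo product counts as two
- for a step with 2 of a species take k times the square, and two of it per event
- the stated concentrations are those of everything mixed, before any reaction; amounts are the same in each set-up
- the feed brings no volume worth counting
- run time (ash): 2.5 min

We call substrate, open intermediate and target together the live pool; the homo step drains it, with no way back. Which given numbers must we know well? The rate constants of opening and binding set how soon balance comes. Opening has a half-life of 0.693 s, forward rate alone, and binding a relaxation half-life of 1.15 s, both ways together, with the partner charge as second intermediate, far shorter than the run. An error in either therefore moves little, and we treat both steps as a pre-equilibrium. Partner's half-life of 0.236 min fits 10.6 times into the closed flask's run, so we leave its lag out of our reckoning for elm, as a correction of unknown size. The binding constant, the opening constant and the partner charge enter the balance directly, and the homo constant enters the pool's size. So the numbers themselves: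

[target]/[open intermediate] = 2.2 L mol⁻¹ × 0.360 M = 0.792

[substrate]/[open intermediate] = 1/0.80

target share = 26.0%

This target share, the part of the live pool standing as target once opening and binding are in balance, becomes 41.3% with a binding constant of 4.40 L mol⁻¹. The open part of the pool is 0.329, so the pool falls at a[pool]², with a = 0.0432 L mol⁻¹ s⁻¹. This takes second intermediate as the full partner charge from the start. By our reckoning:

elm: [pool] = 0.0871 M, target 11.3%

ash: [pool] = 0.151 M when the feed ends, then 0.126 M, target 16.4%

larch: [pool] = 0.0484 M, target 6.30%

maple: target 14.9%, with 12.0% of partner still unturned at the outlet, which this figure leaves out

Our figures for ash and maple lie 1.5 percentage points apart against a margin of 2 points, but the maple figure counts that unturned partner as second intermediate, so we expect the gap to widen and put ash first. The forecast gave ash with 15%, then 12.1% for maple, 6% for larch and 10.3% for elm: “Ash is best by about 3 points.” The simulation gives ash as best, with 15.3% in ash, 12.1% in maple, 6.00% in larch and 10.2% in elm.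

Ash stays this low because target returns to open intermediate and second intermediate: with that return taken away, ash gives 95.7% instead of 15.3%. At the end of ash, target is 24.6% of the live pool, against the 26.0% reckoned. In a neighbour of elm charged with 0.14 M of partner, the reckoned share falls to 12.0%, and that flask ends with target at 11.5% of its live pool.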